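**Assumption (remark on the chemistry):** ring B is numbered as a chroman-4-one (O1, C2, C3, C4, C4a, C5 to C8, C8a); the target has no stereocentre, so no step needs stereocontrol; the irradiation is taken to be run at 254 nm in quartz.

## Analysis of the target

Mallopallidol 16 consists of two hexasubstituted benzene rings joined by a single methylene carbon. Ring A is a 2-methylpropanoyl methylphloroglucinol in which the ketone lies between two free hydroxyls and the oxygen para to it is a methyl ether; ring B is a 5,7-dihydroxy-2,2,6-trimethylchroman-4-one that carries the bridge at C8. C2 of the pyranone bears two methyl groups and there is no stereocentre, so the whole problem is one of regiochemistry. The sensitive parts are the electron-rich polyphenol rings (oxidation), the two aryl ketones and above all the diarylmethane, which has hydroxyls ortho to the bridge on both rings and can fragment through o-quinone methides in alkali or under Lewis and strong Brønsted acids. The difficulty lies in telling apart three oxygens on each ring: on ring A exactly one is methylated, and on ring B the pyranone must be fused through the oxygen para to the C-methyl group (O1, next to C8) and not through the C5 oxygen, which would give the isomeric 8-methylchromanone. The strategy rests on the fact that O1 is a phenol oxygen whose two ortho carbons are C8, which carries the bridge, and C4a, the only ring B carbon that still bears hydrogen once the bridge is in place. A 3-methylbut-2-enoyl group placed on O1 already contains C4, C3, C2 and both methyl groups, and an O-to-C shift can deliver it only to C4a, after which the freed O1 closes onto C2. The same hydroxyl, before it is acylated, directs the bridge to C8, so one oxygen serves both purposes.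

## Retrosynthetic reasoning

**16 to 15.** The two O–CH2OMe acetal bonds on the C5 and C7 oxygens are cut last. These two oxygens must stay masked until the pyranone exists, because a free C5 hydroxyl could close the ring the wrong way. The forward step is a mild acid methanolysis that must spare the bridge and the chromanone.

**15 to 13, through 14.** The pyranone is cut at O1–C2 and C4a–C4. The O1–C2 cut is a retro-oxa-Michael reaction and leads to the o-hydroxyaryl enone 14. The C4a–C4 cut is not traced to an intermolecular Friedel–Crafts acylation, which would need a Lewis acid next to the diarylmethane and the acetals. It is traced to the same acyl group sitting on O1, that is, to ester 13. This builds one ring and two skeletal bonds, brings C4 in at the ketone oxidation level, and fixes the position of the acyl group by substitution alone. The forward reaction must move the acyl group from oxygen to C4a under neutral conditions and then close the ring with a weak base.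

**13 to 11 and 12.** The ester C–O bond is cut, so the acid chloride 12 supplies all five carbons of the pyranone that lie outside the arene. The forward step must acylate the one ring B phenol of 11 in the presence of the two ring A hydroxyls. Those two are flanked on both sides and tied to the ketone, which is the basis for the selectivity.

**11 to 4 and 9, through 10.** The bond between the bridge carbon and C8 of ring B is cut. The ring A partner has only one free ring carbon, so the one-carbon unit can be placed there without ambiguity as the Mannich base 9, which releases the o-quinone methide 10 on heating. The ring B partner 4 is a symmetric mono-phenol with two equivalent ortho carbons; whichever carbon takes the bridge, the other becomes C4a. The forward reaction needs only heat, with no alkali and no Lewis acid.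

**9 to 8, 7, 5 and 6.** The aminomethyl group is removed first (Mannich reaction), then the O-methyl group (selective etherification of the hydroxyl para to the ketone), then the ketone (Friedel–Crafts acylation of 5 with 6). The two free carbons of 5 are equivalent, so the acylation raises no regiochemical question. The methylation is the only step of this branch that relies on selectivity.

**4 to 3, 2 and 1.** The pattern needed for ring B, with the oxygen para to the methyl group free and the two flanking oxygens masked, runs against the steric preference of a direct protection of 5. The phenol C–O bond is therefore cut to a C–B bond (3) and then to a C–H bond (2). In 2 the only ring C–H without an ortho substituent is the one para to the methyl group, so a sterically controlled borylation places the third oxygen where it is needed. Compound 2 comes from 1 by double etherification.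

## Alternatives that were turned down

Alternative 1: ring A assembled by benzannulation.
- Disconnection: three carbon–carbon bonds of ring A are cut. This leads back to the cyclobutenone 5,7-bis(benzyloxy)-8-{[2-(benzyloxy)-4-oxocyclobut-1-en-1-yl]methyl}-2,2,6-trimethylchroman-4-one A2, which already carries ring B, and to the alkyne 1-methoxyprop-1-yne A3.
- Forward key step: on heating, A2 opens to a vinylketene that adds A3 in a [2+2] cycloaddition. The new cyclobutenone opens again and closes by a 6π electrocyclisation to the phenol 5,7-bis(benzyloxy)-8-[6-(benzyloxy)-4-hydroxy-2-methoxy-3-methylbenzyl]-2,2,6-trimethylchroman-4-one A1.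
- For it: the substitution pattern of ring A follows from the connectivity of A2 and A3, so no selective O-methylation of a triol is needed. The step is thermal, and no second chromophore competes for light. On these points it is stronger than the chosen route.
- Against it: A2 already contains the finished chromanone, so the question of which oxygen closes the pyranone is only moved upstream. A2 is a vinylogous ester whose electrocyclic opening is slow, and it takes many steps to make. After A1 the isobutyryl group must still be introduced with 6 under Lewis-acid conditions beside the diarylmethane, followed by a threefold debenzylation.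
- Comparison: the chosen route buys both arenes with their oxygen and methyl pattern in place and spends its steps only on the bridge and the pyranone, which makes it much shorter than a route through A1.

Alternative 2: Petasis condensation and oxa-6π closure.
- Disconnection: C3–C4 and O1–C2 are cut. This leads to the ring B salicylaldehyde 3-[2,4-dihydroxy-6-methoxy-5-methyl-3-(2-methylpropanoyl)benzyl]-2-hydroxy-4,6-bis(methoxymethoxy)-5-methylbenzaldehyde A5 and to (2-methylprop-1-en-1-yl)boronic acid A6.
- Forward key step: A5, a secondary amine and A6 combine to an allylic amine. Loss of the amine gives a vinyl o-quinone methide, which closes to the chromene 1-{3-[(5,7-bis(methoxymethoxy)-2,2,6-trimethyl-2H-chromen-8-yl)methyl]-2,6-dihydroxy-4-methoxy-5-methylphenyl}-2-methylpropan-1-one A4.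
- For it: A5 would come from 11 by an ortho-selective formylation. Only ring B has a free carbon ortho to a hydroxyl, so the site is fixed by carbon substitution and not by the relative reactivity of three hydroxyls. That is more secure than the selective esterification of the chosen route, and the key step is thermal.
- Against it: A4 is at the wrong oxidation level. C4 carries no oxygen, so a Markovnikov hydration of the C3–C4 alkene and an oxidation must follow, in the presence of free phenols and an oxidisable diarylmethane.
- Comparison: the chosen route brings C4 in as a carbonyl group from 12 and needs no redox step after ring formation, whereas A4 still needs two.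

Alternative 3: aryne annulation with a tertiary hydroxy ester.
- Disconnection: O1–C8a and C4a–C4 are cut. This leads to the silyl triflate 2-[6-methoxy-2,4-bis(methoxymethoxy)-5-methyl-3-(2-methylpropanoyl)benzyl]-3,5-bis(methoxymethoxy)-4-methyl-6-(trimethylsilyl)phenyl trifluoromethanesulfonate A9 and to methyl 3-hydroxy-3-methylbutanoate A8.
- Forward key step: a fluoride source turns A9 into the aryne across C4a and C8a. The tertiary alkoxide of A8 adds at C8a and the C4a carbanion attacks the ester, which should give 8-[6-methoxy-2,4-bis(methoxymethoxy)-5-methyl-3-(2-methylpropanoyl)benzyl]-5,7-bis(methoxymethoxy)-2,2,6-trimethylchroman-4-one A7, the fourfold methoxymethyl ether of 16.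
- For it: both bonds of A7 form in one polar step. The C5 alkoxy group polarises the aryne so that the nucleophile is steered to C8a, and there is no photochemistry with its light-absorption problems. On these points it is as strong as or stronger than the chosen key step.
- Against it: a hindered tertiary alkoxide must attack the aryne carbon next to the bulky benzyl group, and the β-alkoxide ester formed from A8 can undergo retro-aldol cleavage. Ring A must be fully etherified because free phenols would add to the aryne, and its ketone is then no longer chelated. A9 needs several extra steps on a pentasubstituted ring, and it discards the phenol oxygen that directed the bridge, only to bring O1 back in from A8. A7 must finally lose four acetals instead of two.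
- Comparison: the chosen route keeps the directing oxygen as O1 and reaches the pyranone in two steps from 11, while the path to A7 spends more steps on A9 alone.

Key step: step 9

## Route

Step 1
Reactants: 1 2-methylresorcinol (2-methylbenzene-1,3-diol)
Product: 2 1,3-bis(methoxymethoxy)-2-methylbenzene
Conditions: MOMCl (2.5 equiv), i-Pr2NEt (3 equiv), CH2Cl2, 0 °C → rt
Reagents that add atoms: chloromethyl methyl ether, COCCl
Why: Double O-alkylation of the phenols gives the bis-acetal; methoxymethyl ethers are stable to base, heat and light and come off with mild acid at the end, and they mask the two oxygens that will flank the ring B methyl group.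

Step 2
Reactants: 2 1,3-bis(methoxymethoxy)-2-methylbenzene
Product: 3 2-[3,5-bis(methoxymethoxy)-4-methylphenyl]-4,4,5,5-tetramethyl-1,3,2-dioxaborolane
Conditions: [Ir(OMe)(cod)]2 (1.5 mol %), 4,4'-di-tert-butyl-2,2'-bipyridine (3 mol %), B2pin2 (1.0 equiv), THF, 80 °C, sealed tube
Reagents that add atoms: bis(pinacolato)diboron, CC1(C)OB(OC1(C)C)B1OC(C)(C)C(C)(C)O1
Why: Iridium-catalysed aromatic C–H borylation is sterically controlled, and the carbon para to the methyl group is the only ring C–H without an ortho substituent, so boron should enter there alone.

Step 3
Reactants: 3 2-[3,5-bis(methoxymethoxy)-4-methylphenyl]-4,4,5,5-tetramethyl-1,3,2-dioxaborolane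
Product: 4 3,5-bis(methoxymethoxy)-4-methylphenol
Conditions: 30% aq. H2O2, aq. NaOH, THF, 0 °C → rt
Reagents that add atoms: hydrogen peroxide, OO
Why: Alkaline peroxide oxidation of the arylboronate (aryl shift from boron to oxygen) replaces boron by hydroxyl at the same carbon; the acetals are stable to base, and the product is the symmetric mono-phenol with two equivalent ortho carbons.

Step 4
Reactants: 5 2-methylphloroglucinol (2-methylbenzene-1,3,5-triol); 6 isobutyryl chloride (2-methylpropanoyl chloride)
Product: 7 2-methyl-1-(2,4,6-trihydroxy-3-methylphenyl)propan-1-one
Conditions: AlCl3 (3.5 equiv), PhNO2/CH2Cl2, 0 °C → rt; aq. HCl work-up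
Reagents that add atoms: none
Why: Friedel–Crafts C-acylation of the highly activated triol; the two free ring carbons of 5 are equivalent, the first acyl group deactivates the ring against a second, and any O-acyl product is carried to the C-acyl ketone by AlCl3.

Step 5
Reactants: 7 2-methyl-1-(2,4,6-trihydroxy-3-methylphenyl)propan-1-one
Product: 8 1-(2,6-dihydroxy-4-methoxy-3-methylphenyl)-2-methylpropan-1-one
Conditions: Me2SO4 (1.0 equiv), K2CO3 (1.0 equiv), acetone, rt → 50 °C
Reagents that add atoms: dimethyl sulfate, COS(=O)(=O)OC
Why: Selective Williamson O-methylation; the hydroxyl para to the ketone is the most acidic and the only one neither next to the acyl group nor able to chelate it, so with one equivalent of base and reagent it should react first.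

Step 6
Reactants: 8 1-(2,6-dihydroxy-4-methoxy-3-methylphenyl)-2-methylpropan-1-one
Product: 9 1-{3-[(dimethylamino)methyl]-2,6-dihydroxy-4-methoxy-5-methylphenyl}-2-methylpropan-1-one
Conditions: aq. CH2O (37%), aq. Me2NH (40%, slight excess), EtOH, 0 °C → rt
Reagents that add atoms: formaldehyde, C=O; dimethylamine, CNC
Why: Mannich aminomethylation at the single free ring carbon of 8, which lies ortho and para to hydroxyls; the excess of amine and the low temperature hold the one-carbon unit as the amine and should suppress the symmetric methylene dimer.

Step 7
Reactants: 9 1-{3-[(dimethylamino)methyl]-2,6-dihydroxy-4-methoxy-5-methylphenyl}-2-methylpropan-1-one; 4 3,5-bis(methoxymethoxy)-4-methylphenol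
Product: 11 1-{2,6-dihydroxy-3-[6-hydroxy-2,4-bis(methoxymethoxy)-3-methylbenzyl]-4-methoxy-5-methylphenyl}-2-methylpropan-1-one, via o-quinone methide 10 (not isolated)
Conditions: 4 (3 equiv), 1,4-dioxane, 100 °C, N2 stream
Reagents that add atoms: none
Why: The phenolic Mannich base loses dimethylamine on heating to give o-quinone methide 10, and the electron-rich phenol 4 adds to it through an ortho carbon (conjugate addition of Friedel–Crafts type), the usual way to unsymmetrical methylene-bridged acylphloroglucinols. Both ortho carbons of 4 are equivalent and the para carbon is blocked, an excess of 4 limits double alkylation, and the neutral medium avoids the alkali-induced scrambling of the bridge.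

Step 8
Reactants: 11 1-{2,6-dihydroxy-3-[6-hydroxy-2,4-bis(methoxymethoxy)-3-methylbenzyl]-4-methoxy-5-methylphenyl}-2-methylpropan-1-one; 12 3-methylbut-2-enoyl chloride
Product: 13 2-[2,4-dihydroxy-6-methoxy-5-methyl-3-(2-methylpropanoyl)benzyl]-3,5-bis(methoxymethoxy)-4-methylphenyl 3-methylbut-2-enoate
Conditions: 12 (1.05 equiv, slow addition), pyridine (3 equiv), CH2Cl2, −20 → 0 °C
Reagents that add atoms: none
Why: O-acylation of a neutral phenol by the acylpyridinium ion; the ring B hydroxyl is electron-rich, has a free ortho position and is not chelated, whereas both ring A hydroxyls are flanked on both sides, conjugated with the ketone and held in its hydrogen bond, so the ring B oxygen should react first. A weak base is chosen so that no ring A phenoxide forms, the acid chloride is not deconjugated through a vinylketene, and the bridge is not exposed to alkali.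

Step 9
Reactants: 13 2-[2,4-dihydroxy-6-methoxy-5-methyl-3-(2-methylpropanoyl)benzyl]-3,5-bis(methoxymethoxy)-4-methylphenyl 3-methylbut-2-enoate
Product: 15 8-[2,4-dihydroxy-6-methoxy-5-methyl-3-(2-methylpropanoyl)benzyl]-5,7-bis(methoxymethoxy)-2,2,6-trimethylchroman-4-one, via o-hydroxyaryl enone 14 (not isolated)
Conditions: hν (254 nm, low-pressure Hg lamp, quartz), degassed MeCN (5 mM), 20 °C; then Et3N, MeCN, 20 → 40 °C, dark
Reagents that add atoms: none
Why: Light of 254 nm excites the aryl ester and breaks its ArO–C(=O) bond homolytically; the phenoxyl and 3-methylbut-2-enoyl radicals recombine inside the solvent cage at C4a, and the cyclohexadienone so formed tautomerises to the chelated o-hydroxyaryl enone 14 (C4a–C4 bond). Triethylamine then allows the regenerated phenol to add to the β,β-dimethyl enone in a 6-endo-trig oxa-Michael closure (O1–C2 bond), which the gem-dimethyl group favours. The closest known reaction type is the photo-Fries rearrangement of aryl 3-methylbut-2-enoates followed by base-mediated cyclisation to 2,2-dimethylchroman-4-ones, used here on a more highly substituted ester. No stereocentre is created, since C2 carries two methyl groups. The site of the acyl shift is set by substitution: the second ortho carbon bears the bridge and the para carbon the methyl group, so recombination at either gives a dienone that cannot enolise and can only fall back to the radical pair. The choice of ring oxygen is set by the methoxymethyl ether on the C5 oxygen, which leaves the C8a oxygen as the only one able to close, so the 8-methyl isomer cannot arise. Ring A should stay a spectator because its ketone is chelated by a free ortho hydroxyl and returns to the ground state by excited-state proton transfer; as it still takes part of the light, the irradiation is run dilute, degassed and to partial conversion, and recovered 13 together with any 11 from cage escape is returned through step 8. No Lewis acid or alkali is present at any point, which protects the diarylmethane.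

Step 10
Reactants: 15 8-[2,4-dihydroxy-6-methoxy-5-methyl-3-(2-methylpropanoyl)benzyl]-5,7-bis(methoxymethoxy)-2,2,6-trimethylchroman-4-one
Product: 16 mallopallidol (8-[2,4-dihydroxy-6-methoxy-5-methyl-3-(2-methylpropanoyl)benzyl]-5,7-dihydroxy-2,2,6-trimethylchroman-4-one)
Conditions: conc. HCl (cat.), MeOH, 40 °C
Reagents that add atoms: none
Why: Acid-catalysed acetal methanolysis frees the C5 and C7 hydroxyls; every ring carbon is substituted, so the released one-carbon fragment cannot alkylate either arene, and the dilute acid and low temperature should leave the bridge and the chromanone intact.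

## Compound list

1 | 2-methylresorcinol (2-methylbenzene-1,3-diol) | Cc1c(O)cccc1O | starting material
2 | 1,3-bis(methoxymethoxy)-2-methylbenzene | COCOc1cccc(OCOC)c1C | intermediate
3 | 2-[3,5-bis(methoxymethoxy)-4-methylphenyl]-4,4,5,5-tetramethyl-1,3,2-dioxaborolane | COCOc1cc(cc(OCOC)c1C)B1OC(C)(C)C(C)(C)O1 | intermediate
4 | 3,5-bis(methoxymethoxy)-4-methylphenol | COCOc1cc(O)cc(OCOC)c1C | intermediate
5 | 2-methylphloroglucinol (2-methylbenzene-1,3,5-triol) | Cc1c(O)cc(O)cc1O | starting material
6 | isobutyryl chloride (2-methylpropanoyl chloride) | CC(C)C(=O)Cl | starting material
7 | 2-methyl-1-(2,4,6-trihydroxy-3-methylphenyl)propan-1-one | CC(C)C(=O)c1c(O)cc(O)c(C)c1O | intermediate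
8 | 1-(2,6-dihydroxy-4-methoxy-3-methylphenyl)-2-methylpropan-1-one | COc1cc(O)c(C(=O)C(C)C)c(O)c1C | intermediate
9 | 1-{3-[(dimethylamino)methyl]-2,6-dihydroxy-4-methoxy-5-methylphenyl}-2-methylpropan-1-one | COc1c(C)c(O)c(C(=O)C(C)C)c(O)c1CN(C)C | intermediate
10 | 3-hydroxy-5-methoxy-4-methyl-6-methylidene-2-(2-methylpropanoyl)cyclohexa-2,4-dien-1-one (ring A o-quinone methide) | C=C1C(=O)C(C(=O)C(C)C)=C(O)C(C)=C1OC | intermediate
11 | 1-{2,6-dihydroxy-3-[6-hydroxy-2,4-bis(methoxymethoxy)-3-methylbenzyl]-4-methoxy-5-methylphenyl}-2-methylpropan-1-one | COc1c(C)c(O)c(C(=O)C(C)C)c(O)c1Cc1c(OCOC)c(C)c(OCOC)cc1O | intermediate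
12 | 3-methylbut-2-enoyl chloride | CC(C)=CC(=O)Cl | starting material
13 | 2-[2,4-dihydroxy-6-methoxy-5-methyl-3-(2-methylpropanoyl)benzyl]-3,5-bis(methoxymethoxy)-4-methylphenyl 3-methylbut-2-enoate | COc1c(C)c(O)c(C(=O)C(C)C)c(O)c1Cc1c(OCOC)c(C)c(OCOC)cc1OC(=O)C=C(C)C | intermediate
14 | 1-{3-[2,4-dihydroxy-6-methoxy-5-methyl-3-(2-methylpropanoyl)benzyl]-2-hydroxy-4,6-bis(methoxymethoxy)-5-methylphenyl}-3-methylbut-2-en-1-one | COc1c(C)c(O)c(C(=O)C(C)C)c(O)c1Cc1c(OCOC)c(C)c(OCOC)c(C(=O)C=C(C)C)c1O | intermediate
15 | 8-[2,4-dihydroxy-6-methoxy-5-methyl-3-(2-methylpropanoyl)benzyl]-5,7-bis(methoxymethoxy)-2,2,6-trimethylchroman-4-one | COc1c(C)c(O)c(C(=O)C(C)C)c(O)c1Cc1c(OCOC)c(C)c(OCOC)c2c1OC(C)(C)CC2=O | intermediate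
16 | mallopallidol (8-[2,4-dihydroxy-6-methoxy-5-methyl-3-(2-methylpropanoyl)benzyl]-5,7-dihydroxy-2,2,6-trimethylchroman-4-one) | COc1c(C)c(O)c(C(=O)C(C)C)c(O)c1Cc1c(O)c(C)c(O)c2c1OC(C)(C)CC2=O | target

## Step count and least certain steps

Total step count: 10. Longest linear sequence: 7 steps (steps 1, 2, 3, 7, 8, 9, 10; the ring A branch, steps 4, 5, 6, 7, 8, 9, 10, is equally long).

**Step 9 (key step).** What is most likely to go wrong is unproductive absorption and quenching. The chelated ring A ketone, and later the chromanone product, absorb at 254 nm. The ring A ketone lies one carbon away from the ester chromophore and may take over its excitation energy before the O–C bond breaks, so conversion could stall. Escape of the radical pair from the cage, which gives back 11, and photochemical deconjugation of the enoate are lesser losses. The fallback runs the same photochemical step on ring B alone, before the bridge is made; it sets out from 4, 12 and 9 and comes back to the route at 16. Compound 4 would be acylated with 12 (pyridine, CH2Cl2) to 3,5-bis(methoxymethoxy)-4-methylphenyl 3-methylbut-2-enoate F1. Irradiation of this ester at 254 nm in MeCN and treatment with Et3N should give 5,7-bis(methoxymethoxy)-2,2,6-trimethylchroman-4-one F2, because the two ortho carbons are equivalent and only the former ester oxygen is free to close. Acid methanolysis would then give 5,7-dihydroxy-2,2,6-trimethylchroman-4-one F3. Heating this chromanone with 9 in 1,4-dioxane should let C8, its only free ring carbon, capture 10 and give 16. The cost is a bridging step on a ring deactivated by the chromanone carbonyl, with the base- and heat-sensitive target as its direct product.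

**Step 8.** What is most likely to go wrong is loss of chemoselectivity. The ring A hydroxyl that is not held in the chelate at a given moment could be acylated as well or instead, which would give mixtures of mono- and diesters; base-induced deconjugation of the acyl group is a second risk. The fallback esterifies before bridging, so that only one hydroxyl is present; it sets out from 4 and 9 and comes back at 13. Compound 4 would be acylated with 12 as described above to 3,5-bis(methoxymethoxy)-4-methylphenyl 3-methylbut-2-enoate F1, and 9 would be N-methylated with MeI to 1-[2,4-dihydroxy-6-methoxy-5-methyl-3-(2-methylpropanoyl)phenyl]-N,N,N-trimethylmethanaminium iodide F4. Heating this salt with an excess of the ester in MeCN at 80 °C should release 10 with a trimethylammonium salt as the only by-product, and a tertiary amine cannot aminolyse the aryl ester. The ring carbon of the ester that lies ortho and para to the two methoxymethoxy groups should capture 10 in a Friedel–Crafts alkylation and give 13 directly. The arene is a weaker nucleophile than the phenol 4, which is why this is the fallback and not the main route.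

**Step 7.** What is most likely to go wrong is double alkylation of 4 at both ortho carbons, and self-condensation of 10 when its capture is slow. The fallback reverses the polarity of the bridge formation; it sets out from 4 and 8 and comes back at 11. Compound 4 would be aminomethylated (aq. CH2O, aq. Me2NH, EtOH) to 2-[(dimethylamino)methyl]-3,5-bis(methoxymethoxy)-4-methylphenol F5, which is easily separated from neutral material by acid–base extraction. Heating this Mannich base with an excess of 8 in xylene at about 130 °C should generate the ring B o-quinone methide. Compound 8 has a single free ring carbon and cannot be alkylated twice, so it should capture the o-quinone methide and give 11.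

**Step 5.** What is most likely to go wrong is methylation at one of the hydroxyls next to the ketone, or a second methylation, which would give isomeric and dimethylated ethers that are hard to separate. The fallback methylates all three hydroxyls and then removes two methyl groups under chelation control; it sets out from 7 and comes back at 8. Exhaustive methylation of 7 (excess Me2SO4, K2CO3, acetone, reflux) would give 2-methyl-1-(2,4,6-trimethoxy-3-methylphenyl)propan-1-one F6. An excess of BCl3 (CH2Cl2, 0 °C → rt, prolonged) should then cleave only the two methyl ethers ortho to the carbonyl group, through the boron chelate of the ketone, and leave the para methyl ether, giving 8.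

## Further compounds

F1 | step 9 | 3,5-bis(methoxymethoxy)-4-methylphenyl 3-methylbut-2-enoate | CC(C)=CC(=O)Oc1cc(OCOC)c(C)c(OCOC)c1
F2 | step 9 | 5,7-bis(methoxymethoxy)-2,2,6-trimethylchroman-4-one | COCOc1cc2OC(C)(C)CC(=O)c2c(OCOC)c1C
F3 | step 9 | 5,7-dihydroxy-2,2,6-trimethylchroman-4-one | Cc1c(O)cc2OC(C)(C)CC(=O)c2c1O
F4 | step 8 | 1-[2,4-dihydroxy-6-methoxy-5-methyl-3-(2-methylpropanoyl)phenyl]-N,N,N-trimethylmethanaminium iodide | COc1c(C)c(O)c(C(=O)C(C)C)c(O)c1C[N+](C)(C)C.[I-]
F5 | step 7 | 2-[(dimethylamino)methyl]-3,5-bis(methoxymethoxy)-4-methylphenol | COCOc1cc(O)c(CN(C)C)c(OCOC)c1C
F6 | step 5 | 2-methyl-1-(2,4,6-trimethoxy-3-methylphenyl)propan-1-one | COc1cc(OC)c(C(=O)C(C)C)c(OC)c1C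
A1 | alternative 1 | 5,7-bis(benzyloxy)-8-[6-(benzyloxy)-4-hydroxy-2-methoxy-3-methylbenzyl]-2,2,6-trimethylchroman-4-one | COc1c(C)c(O)cc(OCc2ccccc2)c1Cc1c(OCc2ccccc2)c(C)c(OCc2ccccc2)c2c1OC(C)(C)CC2=O
A2 | alternative 1 | 5,7-bis(benzyloxy)-8-{[2-(benzyloxy)-4-oxocyclobut-1-en-1-yl]methyl}-2,2,6-trimethylchroman-4-one | O=C1CC(OCc2ccccc2)=C1Cc1c(OCc2ccccc2)c(C)c(OCc2ccccc2)c2c1OC(C)(C)CC2=O
A3 | alternative 1 | 1-methoxyprop-1-yne | CC#COC
A4 | alternative 2 | 1-{3-[(5,7-bis(methoxymethoxy)-2,2,6-trimethyl-2H-chromen-8-yl)methyl]-2,6-dihydroxy-4-methoxy-5-methylphenyl}-2-methylpropan-1-one | COc1c(C)c(O)c(C(=O)C(C)C)c(O)c1Cc1c(OCOC)c(C)c(OCOC)c2c1OC(C)(C)C=C2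
A5 | alternative 2 | 3-[2,4-dihydroxy-6-methoxy-5-methyl-3-(2-methylpropanoyl)benzyl]-2-hydroxy-4,6-bis(methoxymethoxy)-5-methylbenzaldehyde | COc1c(C)c(O)c(C(=O)C(C)C)c(O)c1Cc1c(OCOC)c(C)c(OCOC)c(C=O)c1O
A6 | alternative 2 | (2-methylprop-1-en-1-yl)boronic acid | CC(C)=CB(O)O
A7 | alternative 3 | 8-[6-methoxy-2,4-bis(methoxymethoxy)-5-methyl-3-(2-methylpropanoyl)benzyl]-5,7-bis(methoxymethoxy)-2,2,6-trimethylchroman-4-one | COc1c(C)c(OCOC)c(C(=O)C(C)C)c(OCOC)c1Cc1c(OCOC)c(C)c(OCOC)c2c1OC(C)(C)CC2=O
A8 | alternative 3 | methyl 3-hydroxy-3-methylbutanoate | COC(=O)CC(C)(C)O
A9 | alternative 3 | 2-[6-methoxy-2,4-bis(methoxymethoxy)-5-methyl-3-(2-methylpropanoyl)benzyl]-3,5-bis(methoxymethoxy)-4-methyl-6-(trimethylsilyl)phenyl trifluoromethanesulfonate | COc1c(C)c(OCOC)c(C(=O)C(C)C)c(OCOC)c1Cc1c(OCOC)c(C)c(OCOC)c([Si](C)(C)C)c1OS(=O)(=O)C(F)(F)F
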